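The plan rests on cutting the bay-region biaryl bond between phenanthrene C4 (ring C) and the ring E carbon beside its hydroxyl. Both carbons sit ortho to a free OH, whereas C2 carries Cl, C10a is a fusion carbon, and ring E has an alkylated para carbon and two identical ortho CH sites, so only one C–C union is open. One anodic dehydrogenative coupling makes that bond and thereby closes the 12-membered ring without prefunctionalisation. Its precursor is an open diphenol: 2-chloro-7-methoxyphenanthren-3-ol bearing at C6 a chlorinated ring D, masked as an electron-poor pivalate, whose ethano arm ends in the 4-hydroxyphenyl ring E.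

Key step: step 13

Remark on the chemistry: the target SMILES carries no stereodescriptor, so the hindered biaryl axes and the twisted bay region are taken as unspecified, and 18 and 19 are made as racemates.

Step 1
Reactants: 1 4-bromo-3-methoxybenzaldehyde
Product: 2 4-bromo-2-iodo-5-methoxybenzaldehyde
Conditions: NIS (1.1 equiv), CF3SO3H (0.3 equiv), MeCN, 0 °C to rt
Reagents that add atoms: N-iodosuccinimide, O=C1CCC(=O)N1I
Why: Electrophilic aromatic iodination with acid-activated NIS should go to the free carbon para to the methoxy group (C6 of 1, next to the formyl group), because the only other activated site is wedged between OMe and CHO, and it installs a halide that reacts ahead of the bromide in step 2.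

Step 2
Reactants: 2 4-bromo-2-iodo-5-methoxybenzaldehyde; 3 [3-(benzyloxy)-4-chlorophenyl]boronic acid
Product: 4 3'-(benzyloxy)-5-bromo-4'-chloro-4-methoxybiphenyl-2-carbaldehyde
Conditions: Pd(PPh3)4 (3 mol %), Na2CO3 (2 equiv), DME/H2O 4:1, 65 °C
Reagents that add atoms: none
Why: In this Suzuki–Miyaura coupling zerovalent palladium inserts into the carbon–iodine bond ortho to the aldehyde much faster than into the carbon–bromine or carbon–chlorine bonds, so one equivalent of 3 sets the future C4a–C4b bond with every ring A and ring C substituent already in its final position, a regiochemical certainty that photocyclisation of a stilbene with two meta-substituted rings would not offer.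

Step 3
Reactants: 4 3'-(benzyloxy)-5-bromo-4'-chloro-4-methoxybiphenyl-2-carbaldehyde
Product: 5 3'-(benzyloxy)-5-bromo-4'-chloro-2-ethynyl-4-methoxybiphenyl
Conditions: dimethyl (1-diazo-2-oxopropyl)phosphonate (1.3 equiv), K2CO3 (2 equiv), MeOH/THF 1:1, 0 °C to rt
Reagents that add atoms: dimethyl (1-diazo-2-oxopropyl)phosphonate (Ohira–Bestmann reagent), COP(=O)(OC)C(=[N+]=[N-])C(C)=O
Why: The Ohira–Bestmann variant of the Seyferth–Gilbert homologation turns the aryl aldehyde into the terminal alkyne through a diazoalkene and a 1,2-hydrogen shift of the derived alkylidene carbene, under mild carbonate conditions that leave the halides and the benzyl ether untouched.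

Step 4
Reactants: 5 3'-(benzyloxy)-5-bromo-4'-chloro-2-ethynyl-4-methoxybiphenyl
Product: 6 3-(benzyloxy)-6-bromo-2-chloro-7-methoxyphenanthrene
Conditions: PtCl2 (5 mol %), dry toluene, 80 °C
Reagents that add atoms: none
Why: PtCl2-catalysed 6-endo-dig cycloisomerisation (intramolecular alkyne hydroarylation) of a 2-ethynylbiaryl is an established phenanthrene synthesis, and here the activated terminal alkyne carbon should be attacked by the ring C carbon para to the benzyloxy group, which is both the activated and the unhindered one of the two ortho sites, so that C9–C10 is formed unsubstituted and Cl, OBn, Br and OMe end up on C2, C3, C6 and C7.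

Step 5
Reactants: 6 3-(benzyloxy)-6-bromo-2-chloro-7-methoxyphenanthrene
Product: 7 3-(benzyloxy)-2-chloro-7-methoxyphenanthrene-6-boronic acid pinacol ester
Conditions: B2pin2 (1.2 equiv), Pd(dppf)Cl2 (3 mol %), KOAc (3 equiv), 1,4-dioxane, 90 °C
Reagents that add atoms: bis(pinacolato)diboron, CC1(C)OB(OC1(C)C)B1OC(C)(C)C(C)(C)O1
Why: Miyaura borylation with Pd(dppf)Cl2 exchanges the aryl bromide but not the electron-rich aryl chloride, and placing boron on the phenanthrene, which has only one ortho substituent, avoids a 2,6-disubstituted ring D boronate that would be prone to protodeboronation.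

Step 6
Reactants: 8 2-bromo-3-hydroxybenzaldehyde
Product: 9 2-bromo-6-chloro-3-hydroxybenzaldehyde
Conditions: NCS (1.05 equiv), p-TsOH·H2O (10 mol %), MeCN, 0 °C to rt
Reagents that add atoms: N-chlorosuccinimide, O=C1CCC(=O)N1Cl
Why: Electrophilic aromatic chlorination of the phenol supplies the ring D chlorine that 8 lacks, since one ortho carbon is blocked by bromine and the hydroxyl should direct mainly to its para carbon (C6), the position at which 3-hydroxybenzaldehydes are preferentially halogenated, the 4-chloro isomer being removed by crystallisation or chromatography.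

Step 7
Reactants: 9 2-bromo-6-chloro-3-hydroxybenzaldehyde
Product: 10 2-bromo-4-chloro-3-formylphenyl pivalate
Conditions: PivCl (1.2 equiv), Et3N (1.5 equiv), DMAP (5 mol %), CH2Cl2, 0 °C to rt
Reagents that add atoms: pivaloyl chloride, CC(C)(C)C(=O)Cl
Why: DMAP-catalysed O-acylation installs a hindered ester that, unlike an acetate, should withstand the ylide of step 9, the aqueous phosphate of step 11 and BCl3 in step 12, so the group that later keeps ring D electron-poor at the anode needs no late selective introduction.

Step 8
Reactants: 11 4-(benzyloxy)benzyl chloride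
Product: 12 [4-(benzyloxy)benzyl]triphenylphosphonium chloride
Conditions: PPh3 (1.05 equiv), toluene, reflux
Reagents that add atoms: triphenylphosphine, c1ccc(cc1)P(c1ccccc1)c1ccccc1
Why: SN2 quaternisation of PPh3 by the benzylic chloride gives the salt, which should crystallise from the hot toluene.

Step 9
Reactants: 12 [4-(benzyloxy)benzyl]triphenylphosphonium chloride; 10 2-bromo-4-chloro-3-formylphenyl pivalate
Product: 14 3-{2-[4-(benzyloxy)phenyl]ethenyl}-2-bromo-4-chlorophenyl pivalate (E/Z mixture), via benzylidenephosphorane 13 (not isolated)
Conditions: NaN(SiMe3)2 (1.0 equiv relative to 12), THF, 0 °C; then 10, −78 °C to rt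
Reagents that add atoms: none
Why: Wittig olefination of the electrophilic 2,6-dihalobenzaldehyde with the preformed semistabilised ylide forms the two-carbon bridge between rings D and E, no free base being left to attack the pivalate and the alkene geometry being irrelevant because it is erased in step 10.

Step 10
Reactants: 14 3-{2-[4-(benzyloxy)phenyl]ethenyl}-2-bromo-4-chlorophenyl pivalate
Product: 15 3-{2-[4-(benzyloxy)phenyl]ethyl}-2-bromo-4-chlorophenyl pivalate
Conditions: TsNHNH2 (6 equiv, in portions), NaOAc buffer, THF/H2O 1:1, reflux
Reagents that add atoms: none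
Why: Diimide reduction (concerted syn transfer of two hydrogens from HN=NH generated from the sulfonyl hydrazide) saturates the stilbene double bond without touching the aryl bromide, the aryl chloride or the benzyl ether, all of which would be at risk under hydrogenation over palladium.

Step 11
Reactants: 7 3-(benzyloxy)-2-chloro-7-methoxyphenanthrene-6-boronic acid pinacol ester; 15 3-{2-[4-(benzyloxy)phenyl]ethyl}-2-bromo-4-chlorophenyl pivalate
Product: 16 2-[3-(benzyloxy)-2-chloro-7-methoxyphenanthren-6-yl]-3-{2-[4-(benzyloxy)phenyl]ethyl}-4-chlorophenyl pivalate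
Conditions: Pd(OAc)2 (5 mol %), SPhos (10 mol %), K3PO4 (3 equiv), toluene/H2O 10:1, 80 °C
Reagents that add atoms: none
Why: Suzuki–Miyaura coupling with the bulky, electron-rich SPhos ligand is the standard answer to tri-ortho-substituted biaryls, the bromide next to the electron-withdrawing pivalate should undergo oxidative addition well before either electron-rich aryl chloride at this temperature, and aryl pivalates are known to survive palladium-catalysed couplings in biphasic phosphate.

Step 12
Reactants: 16 2-[3-(benzyloxy)-2-chloro-7-methoxyphenanthren-6-yl]-3-{2-[4-(benzyloxy)phenyl]ethyl}-4-chlorophenyl pivalate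
Product: 17 4-chloro-2-(2-chloro-3-hydroxy-7-methoxyphenanthren-6-yl)-3-[2-(4-hydroxyphenyl)ethyl]phenyl pivalate (seco diphenol)
Conditions: BCl3 (1 M in CH2Cl2, 5 equiv), C6HMe5 (8 equiv), CH2Cl2, −78 °C; then H2O
Reagents that add atoms: none
Why: Lewis-acid debenzylation with BCl3 and pentamethylbenzene as a non-basic benzyl-cation scavenger cleaves both aryl benzyl ethers at low temperature, while the aryl methyl ether, the pivalate, the aryl chlorides and the C9–C10 bond, which hydrogenolysis would endanger, should stay intact.

Step 13
Reactants: 17 seco diphenol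
Product: 18 ring D pivalate of the target (macrocycle with the C4–ring E bond)
Conditions: boron-doped diamond anode, Pt cathode, undivided cell, Bu3MeN(O3SOMe) (0.1 M), (CF3)2CHOH, 17 fed by syringe pump (at most 2 mM), 1 mA cm−2, 2.1 F mol−1, 40 °C
Reagents that add atoms: none
Why: Proposed new method: the 2-chloro-3-phenanthrol is the easier of the two phenols to oxidise, so loss of an electron and a proton at the diamond anode gives its phenoxyl radical with the spin concentrated at C4, an ortho carbon of the ring E phenol, still nucleophilic though hydrogen-bonded to the fluorinated alcohol, adds to C4, and a second electron loss followed by two keto–enol shifts delivers the 2,2'-biphenol while protons are reduced to hydrogen at the cathode. The nearest known reactions are intermolecular anodic phenol–phenol and phenol–naphthol cross-couplings in this medium and the chemical C4–C4' oxidative dimerisation of 3-phenanthrols, whereas use of this manifold to close a strained macrocycle has no precedent. The single ring formed is the 12-membered one (C4, C4a, C4b, C5, C6, two ring D carbons, both CH2 groups, three ring E carbons), closed end to end by intramolecular radical–arene C–C coupling. No stereocentre is created, and the new hindered axis together with the bay twist is obtained as a racemate. Site selectivity is secured by the substrate, since C2 is chlorinated, C10a bears no hydrogen, the ring E para carbon carries the ethano bridge and its two ortho carbons are equivalent, and the pivalate lifts ring D above the working potential and takes away its nucleophilicity. Ring closure must also beat dimerisation, which is addressed by slow feeding so that the stationary concentration of 17 stays in the low millimolar range, and solvation of the biphenol by the fluorinated alcohol should slow its further oxidation.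

Step 14
Reactants: 18 ring D pivalate of the target
Product: 19 CNP0310669.0 (target)
Conditions: NaOMe (5 equiv), MeOH/THF 2:1, argon, rt to 40 °C; then 1 M HCl
Reagents that add atoms: none
Why: Base-mediated transesterification of the aryl pivalate, whose 4-chlorophenoxide is a good leaving group, frees the last phenol under oxygen-free conditions that protect the electron-rich biphenol, and nothing else in 18 is base-labile.

Compound list
1 | 4-bromo-3-methoxybenzaldehyde | COc1cc(C=O)ccc1Br | starting material
2 | 4-bromo-2-iodo-5-methoxybenzaldehyde | COc1cc(C=O)c(I)cc1Br | intermediate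
3 | [3-(benzyloxy)-4-chlorophenyl]boronic acid | OB(O)c1ccc(Cl)c(OCc2ccccc2)c1 | starting material
4 | 3'-(benzyloxy)-5-bromo-4'-chloro-4-methoxybiphenyl-2-carbaldehyde | COc1cc(C=O)c(cc1Br)-c1ccc(Cl)c(OCc2ccccc2)c1 | intermediate
5 | 3'-(benzyloxy)-5-bromo-4'-chloro-2-ethynyl-4-methoxybiphenyl | COc1cc(C#C)c(cc1Br)-c1ccc(Cl)c(OCc2ccccc2)c1 | intermediate
6 | 3-(benzyloxy)-6-bromo-2-chloro-7-methoxyphenanthrene | COc1cc2ccc3cc(Cl)c(OCc4ccccc4)cc3c2cc1Br | intermediate
7 | 3-(benzyloxy)-2-chloro-7-methoxyphenanthrene-6-boronic acid pinacol ester | COc1cc2ccc3cc(Cl)c(OCc4ccccc4)cc3c2cc1B1OC(C)(C)C(C)(C)O1 | intermediate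
8 | 2-bromo-3-hydroxybenzaldehyde | O=Cc1cccc(O)c1Br | starting material
9 | 2-bromo-6-chloro-3-hydroxybenzaldehyde | O=Cc1c(Cl)ccc(O)c1Br | intermediate
10 | 2-bromo-4-chloro-3-formylphenyl pivalate | CC(C)(C)C(=O)Oc1ccc(Cl)c(C=O)c1Br | intermediate
11 | 4-(benzyloxy)benzyl chloride | ClCc1ccc(OCc2ccccc2)cc1 | starting material
12 | [4-(benzyloxy)benzyl]triphenylphosphonium chloride | [Cl-].C(Oc1ccc(C[P+](c2ccccc2)(c2ccccc2)c2ccccc2)cc1)c1ccccc1 | intermediate
13 | [4-(benzyloxy)benzylidene]triphenylphosphorane (ylide, not isolated) | C(Oc1ccc(C=P(c2ccccc2)(c2ccccc2)c2ccccc2)cc1)c1ccccc1 | intermediate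
14 | 3-{2-[4-(benzyloxy)phenyl]ethenyl}-2-bromo-4-chlorophenyl pivalate (E/Z mixture, geometry erased in step 10) | CC(C)(C)C(=O)Oc1ccc(Cl)c(C=Cc2ccc(OCc3ccccc3)cc2)c1Br | intermediate
15 | 3-{2-[4-(benzyloxy)phenyl]ethyl}-2-bromo-4-chlorophenyl pivalate | CC(C)(C)C(=O)Oc1ccc(Cl)c(CCc2ccc(OCc3ccccc3)cc2)c1Br | intermediate
16 | 2-[3-(benzyloxy)-2-chloro-7-methoxyphenanthren-6-yl]-3-{2-[4-(benzyloxy)phenyl]ethyl}-4-chlorophenyl pivalate | COc1cc2ccc3cc(Cl)c(OCc4ccccc4)cc3c2cc1-c1c(OC(=O)C(C)(C)C)ccc(Cl)c1CCc1ccc(OCc2ccccc2)cc1 | intermediate
17 | 4-chloro-2-(2-chloro-3-hydroxy-7-methoxyphenanthren-6-yl)-3-[2-(4-hydroxyphenyl)ethyl]phenyl pivalate (seco diphenol) | COc1cc2ccc3cc(Cl)c(O)cc3c2cc1-c1c(OC(=O)C(C)(C)C)ccc(Cl)c1CCc1ccc(O)cc1 | intermediate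
18 | ring D pivalate of the target (12-membered macrocycle, racemic) | COc1cc2ccc3cc(Cl)c(O)c4c3c2cc1-c1c(OC(=O)C(C)(C)C)ccc(Cl)c1CCc1ccc(O)c-4c1 | intermediate
19 | CNP0310669.0 | COc1cc2ccc3cc(Cl)c(O)c4c3c2cc1-c1c(O)ccc(Cl)c1CCc1ccc(O)c-4c1 | target

Total step count: 14.
Longest linear sequence: 9 steps (1 to 2, 4, 5, 6, 7, 16, 17, 18, 19; steps 1–5 and 11–14).

Steps most likely to fail

1. Step 13, the new method.
   - What may go wrong: closure of the strained ring may be too slow. Intermolecular C–C or C–O coupling, oligomerisation, further oxidation of the biphenol or fouling of the anode would then consume the material.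
   - Fallback with known chemistry, setting out from 17 and returning at 18: both termini are prefunctionalised and joined by palladium catalysis. NBS (2 equiv, MeCN, 0 °C) should brominate C4 of the phenanthrol and one ortho carbon of the ring E phenol to give the dibromo diphenol F1. MOMCl and iPr2NEt in CH2Cl2 cap both phenols to give the bis(methoxymethyl) ether F2. A one-pot Miyaura borylation and intramolecular Suzuki–Miyaura macrocyclisation follows (B2pin2, Pd(dppf)Cl2, KOAc then K3PO4, DMSO, 80 °C, 2 mM); this method is established for strained biaryl macrocycles. It first borylates the less hindered ring E bromide to the ring E pinacol boronate F3, which is not isolated, and then closes the ring to the macrocyclic bis(methoxymethyl) ether F4. HCl in iPrOH/THF/H2O at 40 °C removes both acetals without touching the pivalate and gives 18.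

2. Step 11.
   - What may go wrong: oxidative addition at the bromide flanked on both sides may be slow enough for protodeboronation of 7, insertion into a carbon–chlorine bond or hydrolysis of the pivalate to compete.
   - Fallback, setting out from 7 and 10 and returning at 16: the order of bond formation is changed so that the cross-coupling takes place on a bromide activated by an ortho formyl group. 7 and 10 are coupled with Pd(PPh3)4 and Na2CO3 in DME/H2O at 80 °C, a catalyst that leaves aryl chlorides alone, to give the biaryl aldehyde F5. Wittig reaction with ylide 13 gives the stilbene F6. Diimide reduction as in step 10 gives 16.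

3. Step 6.
   - What may go wrong: the hydroxyl may not discriminate well enough between its free ortho and para carbons, and a second chlorination may follow.
   - Fallback, setting out from 8 and returning at 10: the site is fixed by the aldehyde rather than by the phenol. 8 is first esterified (PivCl, Et3N, DMAP, CH2Cl2) to 2-bromo-3-formylphenyl pivalate F7. A palladium-catalysed ortho C–H chlorination of the benzaldehyde through a transient imine directing group (Pd(OAc)2, a catalytic electron-poor aniline, NCS, CF3CO2H, 1,2-dichloroethane, 80 °C) then chlorinates the only C–H bond ortho to the formyl group and gives 10 directly.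

Further compounds
F1 | step 13 | 2-(4-bromo-2-chloro-3-hydroxy-7-methoxyphenanthren-6-yl)-3-[2-(3-bromo-4-hydroxyphenyl)ethyl]-4-chlorophenyl pivalate | COc1cc2ccc3cc(Cl)c(O)c(Br)c3c2cc1-c1c(OC(=O)C(C)(C)C)ccc(Cl)c1CCc1ccc(O)c(Br)c1
F2 | step 13 | bis(methoxymethyl) ether of F1 | COCOc1c(Cl)cc2ccc3cc(OC)c(cc3c2c1Br)-c1c(OC(=O)C(C)(C)C)ccc(Cl)c1CCc1ccc(OCOC)c(Br)c1
F3 | step 13 | ring E pinacol boronate derived from F2 (not isolated) | COCOc1c(Cl)cc2ccc3cc(OC)c(cc3c2c1Br)-c1c(OC(=O)C(C)(C)C)ccc(Cl)c1CCc1ccc(OCOC)c(c1)B1OC(C)(C)C(C)(C)O1
F4 | step 13 | bis(methoxymethyl) ether of 18 | COc1cc2ccc3cc(Cl)c(OCOC)c4c3c2cc1-c1c(OC(=O)C(C)(C)C)ccc(Cl)c1CCc1ccc(OCOC)c-4c1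
F5 | step 11 | 2-[3-(benzyloxy)-2-chloro-7-methoxyphenanthren-6-yl]-4-chloro-3-formylphenyl pivalate | COc1cc2ccc3cc(Cl)c(OCc4ccccc4)cc3c2cc1-c1c(OC(=O)C(C)(C)C)ccc(Cl)c1C=O
F6 | step 11 | 2-[3-(benzyloxy)-2-chloro-7-methoxyphenanthren-6-yl]-3-{2-[4-(benzyloxy)phenyl]ethenyl}-4-chlorophenyl pivalate (E/Z mixture) | COc1cc2ccc3cc(Cl)c(OCc4ccccc4)cc3c2cc1-c1c(OC(=O)C(C)(C)C)ccc(Cl)c1C=Cc1ccc(OCc2ccccc2)cc1
F7 | step 6 | 2-bromo-3-formylphenyl pivalate | CC(C)(C)C(=O)Oc1cccc(C=O)c1Br
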